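**Retrosynthetic overview**

1. The target 28 comes from triol 24 by angeloylation in two stages (primary C-15 hydroxyl first, then the two secondary hydroxyls with angelic anhydride). Triol 24 comes from keto thioester 21 by anti-1,3 reduction at C-7 directed by O-9, reduction of the C-15 thioester to CH2OH, and re-oxidation at C-1.
2. Key disconnection: the C-5/C-11 and C-6/C-7 bonds of 21, leading back to the monocyclic cyclohexenone 18. The enabling feature is that C-15, raised to the thioester level, stands 1,5 to the C-1 ketone through C-11, C-5 and C-6 (Michael retron) and 1,3 to the C-7 oxygen (Claisen retron); C-7/C-8/C-9 are carried as a β-lactone.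
3. 18 comes from enone 8 by opening a lactone acetal (C-5 as thioester, then aldehyde, then enethioate) and a catalytic ketene–aldehyde cyclocondensation (C-9).
4. 8 comes from a Diels–Alder reaction of Danishefsky's diene with a menthyloxy butenolide; the bought auxiliary sets C-4 and C-10, and every later stereocentre is relayed from them or set by catalyst (C-9).
5. Ring order: six-membered enone ring (C-1 to C-4, C-10, C-11), then β-lactone (temporary), then in the key step the four-membered ring (C-4/C-5/C-11/C-10) and the seven-membered ring (C-5 to C-10 with C-11).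

Key step: step 11

Remark: longipinane numbering is used (C-1 ketone, C-2=C-3, CH3-12 on C-3, CH3-13 on C-10, CH3-14 and CH2O-15 on C-6). It is assumed that the (5S) diastereomer of 3 is the one that crystallises, as the mirror image of the menthol-derived butenolide acetals of the other series. Angelic acid and angelic anhydride are both taken as purchasable reagents.

**Route**

Step 1
Reactants: 1 5-hydroxy-4-methylfuran-2(5H)-one; 2 (+)-menthol
Product: 3 (5S)-4-methyl-5-[(1S,2R,5S)-menthyloxy]furan-2(5H)-one
Conditions: camphorsulfonic acid (cat.), toluene, reflux, Dean–Stark; crystallisation from hexane, mother liquor re-equilibrated with acid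
Reagents that add atoms: none
Why: Acid-catalysed acetalisation of the lactol with the bought chiral alcohol should give both C-5 epimers, which interconvert under the acid, and the acetal centre is set by crystallisation of the (5S) diastereomer.

Step 2
Reactants: 3 menthyloxy butenolide; 4 Danishefsky's diene
Product: 6 3-[(1S,2R,5S)-menthyloxy]-3a-methyl-3a,4-dihydro-2-benzofuran-1,5(3H,7aH)-dione, via cycloadduct silyl enol ether 5 (not isolated)
Conditions: toluene, 130 °C, sealed tube; then 0.1 M HCl, THF, 0 °C
Reagents that add atoms: none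
Why: Diels–Alder reaction in which the silyloxy-bearing diene terminus bonds to the β-carbon of the butenolide (quaternary C-10) and the methoxy terminus to the α-carbon (C-4); addition anti to the menthyloxy group and suprafacial on the dienophile should set C-4 and C-10 cis, and acid unmasks the enone by loss of methanol.

Step 3
Reactants: 6 enone lactone acetal
Product: 7 3-menthyloxy-3a,7-dimethyl-5-(trimethylsilyloxy)-3a,4,7,7a-tetrahydro-2-benzofuran-1(3H)-one
Conditions: Me2CuLi (from MeLi and CuI), Me3SiCl, THF/Et2O, −78 °C; Et3N, pentane work-up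
Reagents that add atoms: lithium dimethylcuprate [Li+].C[Cu-]C; chlorotrimethylsilane C[Si](C)(C)Cl
Why: Conjugate addition of the Gilman cuprate, accelerated by Me3SiCl, which traps the enolate regiospecifically as the silyl enol ether; the methyl group should enter trans to the ring-fusion carbonyl, a centre that is removed in the next step.

Step 4
Reactants: 7 silyl enol ether
Product: 8 3-[(1S,2R,5S)-menthyloxy]-3a,7-dimethyl-3a,4-dihydro-2-benzofuran-1,5(3H,7aH)-dione
Conditions: Pd(OAc)2 (1.1 equiv), MeCN, 25 °C
Reagents that add atoms: none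
Why: Saegusa–Ito oxidation; palladation of the silyl enol ether and β-hydride elimination towards the methyl-bearing carbon should return the enone, now carrying CH3-12, and no stereocentre is formed.

Step 5
Reactants: 8 methyl enone lactone acetal
Product: 9 S-ethyl 6-formyl-2,6-dimethyl-4-oxocyclohex-2-ene-1-carbothioate (thioester cis to formyl)
Conditions: Me3Al, EtSH, CH2Cl2, 0 °C to 25 °C; aqueous Rochelle salt
Reagents that add atoms: ethanethiol CCS
Why: The aluminium thiolate opens the lactone at its carbonyl (the usual lactone-to-thioester conversion), and the hemiacetal alkoxide set free collapses to the C-9 aldehyde with loss of the auxiliary; the conditions are not basic, so C-4 should not epimerise.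

Step 6
Reactants: 9 thioester aldehyde
Product: 10 S-ethyl 2,6-dimethyl-4-oxo-6-[(2R)-4-oxooxetan-2-yl]cyclohex-2-ene-1-carbothioate
Conditions: AcCl, iPr2NEt, O-trimethylsilylquinine (10 mol%), LiClO4, CH2Cl2/Et2O, −78 °C
Reagents that add atoms: acetyl chloride CC(=O)Cl
Why: Catalytic asymmetric acyl halide–aldehyde cyclocondensation (ketene made in situ, ammonium enolate aldol-lactonisation) on a non-enolisable aldehyde; the alkaloid catalyst (reagent control) is chosen to set C-9 as R.

Step 7
Reactants: 10 β-lactone thioester
Product: 11 2,6-dimethyl-4-oxo-6-[(2R)-4-oxooxetan-2-yl]cyclohex-2-ene-1-carbaldehyde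
Conditions: Et3SiH, Pd/C (10% Pd on carbon), acetone, 25 °C
Reagents that add atoms: none
Why: Fukuyama reduction; zerovalent palladium inserts into the C–S bond and the acylpalladium is reduced by the silane, which should give the aldehyde without touching the lactone, the ketone or C-4.

Step 8
Reactants: 12 2-bromopropanoyl bromide; 13 2-methylpropane-2-thiol
Product: 14 S-tert-butyl 2-bromopropanethioate
Conditions: pyridine, CH2Cl2, 0 °C
Reagents that add atoms: none
Why: Nucleophilic acyl substitution of the acid bromide by the thiol; the α-bromide is kept.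

Step 9
Reactants: 14 bromo thioester; 15 triphenylphosphine
Product: 17 S-tert-butyl 2-(triphenyl-λ5-phosphanylidene)propanethioate, via phosphonium bromide 16 (not isolated)
Conditions: toluene, 80 °C; then aqueous NaOH, CH2Cl2, 0 °C
Reagents that add atoms: none
Why: SN2 quaternisation of PPh3 by the α-bromo thioester followed by deprotonation gives the stabilised ylide.

Step 10
Reactants: 11 aldehyde; 17 ylide
Product: 18 S-tert-butyl (2E)-3-{2,6-dimethyl-4-oxo-6-[(2R)-4-oxooxetan-2-yl]cyclohex-2-en-1-yl}-2-methylprop-2-enethioate
Conditions: CH2Cl2, 40 °C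
Reagents that add atoms: none
Why: Wittig olefination with a stabilised α-branched ylide should give the E-enethioate (thioester trans to the ring) under neutral conditions that leave the epimerisable C-4 centre and the β-lactone alone.

Step 11
Reactants: 18 enethioate β-lactone
Product: 21 S-tert-butyl 9-hydroxy-1,7-dioxolongipin-2-ene-15-thioate, via lithium dienolate 19 (not isolated), via cyclobutane thioester enolate 20 (not isolated)
Conditions: LiHMDS (1.05 equiv), THF (0.005 M), −78 °C, then −40 °C; AcOH, −78 °C
Reagents that add atoms: none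
Why: Proposed new method: LiHMDS removes a C-11 proton (kinetic α′-enolate 19), which adds 4-(enolexo)-exo-trig to the β-carbon of the enethioate to give enolate 20, and 20 opens the β-lactone at its carbonyl carbon (7-(enolexo)-exo-trig Claisen-type acyl transfer), so that the C-5/C-11 and C-6/C-7 bonds and the four- and seven-membered rings arise in one operation; the closest known reactions are intramolecular Michael–Claisen annulations and the C-acylation of lithium enolates by β-lactones, whereas closure of a cyclobutane by enolate conjugate addition has no direct precedent. The conjugate addition alone is estimated to be about thermoneutral (a thioester enolate is gained, roughly 30 kcal/mol of ring strain is paid) and reversible, and the irreversible opening of the β-lactone (about 23 kcal/mol of strain released) should pull it forward. C-5 and C-11 are fixed by the ring system, because only the adduct with the enolate arm anti to the enone bridge and syn to the lactone arm on C-10 can reach the lactone, and the other one reverts. C-6 is set in the acyl transfer, where lithium is expected to bridge the enolate oxygen and the ring oxygen of the lactone, which places the thioester on the face of the departing O-9; C-9 is carried over with retention because the acyl–oxygen bond is the one that breaks. The step needs the four-membered closure to win over every other reaction of 19, and three features of 18 are meant to secure this: the E-geometry keeps the thioester carbonyl out of reach of C-11, a direct attack of C-11 on the lactone carbonyl would have to pass through a 5-oxabicyclo[2.1.1]hexane, and the tert-butyl thioester together with the quench at −78 °C keeps the liberated C-9 alkoxide from translactonising.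

Step 12
Reactants: 21 keto thioester
Product: 22 S-tert-butyl 7,9-dihydroxy-1-oxolongipin-2-ene-15-thioate (O-7 anti to O-9)
Conditions: Me4NBH(OAc)3, MeCN/AcOH, −30 °C
Reagents that add atoms: none
Why: Evans–Saksena reduction; the C-9 hydroxyl binds boron and delivers hydride to the C-7 ketone from its own face, which should give the 1,3-anti diol and leave the enone and the thioester untouched.

Step 13
Reactants: 22 diol thioester
Product: 23 longipin-2-ene-1,7,9,15-tetrol (both C-1 epimers)
Conditions: LiAlH4, THF, 0 °C
Reagents that add atoms: none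
Why: Hydride reduction of the thioester to the neopentyl primary alcohol; the enone is reduced 1,2 at the same time to a mixture of allylic alcohols, which the next step corrects.

Step 14
Reactants: 23 tetrol
Product: 24 7,9,15-trihydroxylongipin-2-en-1-one
Conditions: MnO2 (activated, excess), CH2Cl2, 25 °C
Reagents that add atoms: none
Why: MnO2 should oxidise only the allylic alcohol, so both C-1 epimers converge on the enone.

Step 15
Reactants: 24 triol; 25 angelic acid
Product: 26 15-(angeloyloxy)-7,9-dihydroxylongipin-2-en-1-one
Conditions: 25 (1.2 equiv), 2,4,6-trichlorobenzoyl chloride (1.2 equiv), Et3N, toluene, 25 °C; then 24, toluene, 60 °C (no DMAP)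
Reagents that add atoms: none
Why: Yamaguchi-type esterification through the mixed trichlorobenzoic anhydride of angelic acid, run without a nucleophilic catalyst so that the Z-geometry is expected to be kept; the primary C-15 hydroxyl should react ahead of the two secondary hydroxyls that flank quaternary carbons, and any more highly acylated material converges on the target in the next step.

Step 16
Reactants: 26 mono-angelate diol; 27 angelic anhydride
Product: 28 7,9,15-tris(angeloyloxy)longipin-2-en-1-one (target)
Conditions: LiHMDS (2.0 equiv), THF, −20 °C; then 27 (4 equiv), −20 °C to 25 °C; cold 0.5 M HCl work-up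
Reagents that add atoms: none
Why: Acylation of the lithium alkoxides of the two hindered secondary hydroxyls by the symmetrical anhydride, an angeloylation without nucleophilic catalyst in which the Z-geometry is expected to be kept; the base is limited to one equivalent per hydroxyl, the C-1 ketone has only a bridgehead α′-hydrogen, and no stereocentre is formed.

**Compound list**

1 | 5-hydroxy-4-methylfuran-2(5H)-one (racemic lactol) | CC1=CC(=O)OC1O | starting material
2 | (+)-menthol, (1S,2R,5S)-5-methyl-2-(propan-2-yl)cyclohexan-1-ol | CC(C)[C@H]1CC[C@H](C)C[C@@H]1O | starting material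
3 | (5S)-4-methyl-5-[(1S,2R,5S)-menthyloxy]furan-2(5H)-one | CC1=CC(=O)O[C@@H]1O[C@H]1C[C@@H](C)CC[C@@H]1C(C)C | intermediate
4 | Danishefsky's diene, (E)-1-methoxy-3-(trimethylsilyloxy)buta-1,3-diene | CO/C=C/C(=C)O[Si](C)(C)C | starting material
5 | Diels–Alder adduct of 3 and 4: cis-fused 7-methoxy-5-(trimethylsilyloxy) silyl enol ether, methoxy epimers | C[C@]12CC(O[Si](C)(C)C)=CC(OC)[C@H]1C(=O)O[C@@H]2O[C@H]1C[C@@H](C)CC[C@@H]1C(C)C | intermediate
6 | 3-[(1S,2R,5S)-menthyloxy]-3a-methyl-3a,4-dihydro-2-benzofuran-1,5(3H,7aH)-dione; cis-fused, menthyloxy group, 3a-methyl and H-7a on one face | C[C@]12CC(=O)C=C[C@H]1C(=O)O[C@@H]2O[C@H]1C[C@@H](C)CC[C@@H]1C(C)C | intermediate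
7 | 3-menthyloxy-3a,7-dimethyl-5-(trimethylsilyloxy)-3a,4,7,7a-tetrahydro-2-benzofuran-1(3H)-one; 7-methyl trans to the lactone carbonyl | C[C@]12CC(O[Si](C)(C)C)=C[C@H](C)[C@H]1C(=O)O[C@@H]2O[C@H]1C[C@@H](C)CC[C@@H]1C(C)C | intermediate
8 | 3-[(1S,2R,5S)-menthyloxy]-3a,7-dimethyl-3a,4-dihydro-2-benzofuran-1,5(3H,7aH)-dione; ring fusion and acetal as in 6 | C[C@]12CC(=O)C=C(C)[C@H]1C(=O)O[C@@H]2O[C@H]1C[C@@H](C)CC[C@@H]1C(C)C | intermediate
9 | S-ethyl 6-formyl-2,6-dimethyl-4-oxocyclohex-2-ene-1-carbothioate; thioester cis to formyl | CCSC(=O)[C@@H]1C(C)=CC(=O)C[C@]1(C)C=O | intermediate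
10 | S-ethyl 2,6-dimethyl-4-oxo-6-[(2R)-4-oxooxetan-2-yl]cyclohex-2-ene-1-carbothioate; thioester cis to the oxetanone | CCSC(=O)[C@@H]1C(C)=CC(=O)C[C@]1(C)[C@H]1CC(=O)O1 | intermediate
11 | 2,6-dimethyl-4-oxo-6-[(2R)-4-oxooxetan-2-yl]cyclohex-2-ene-1-carbaldehyde; formyl cis to the oxetanone | O=C[C@@H]1C(C)=CC(=O)C[C@]1(C)[C@H]1CC(=O)O1 | intermediate
12 | 2-bromopropanoyl bromide (racemic) | CC(Br)C(=O)Br | starting material
13 | 2-methylpropane-2-thiol | CC(C)(C)S | starting material
14 | S-tert-butyl 2-bromopropanethioate (racemic) | CC(Br)C(=O)SC(C)(C)C | intermediate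
15 | triphenylphosphine | c1ccc(cc1)P(c1ccccc1)c1ccccc1 | starting material
16 | [1-(tert-butylsulfanyl)-1-oxopropan-2-yl]triphenylphosphonium bromide | CC(C(=O)SC(C)(C)C)[P+](c1ccccc1)(c1ccccc1)c1ccccc1.[Br-] | intermediate
17 | S-tert-butyl 2-(triphenyl-λ5-phosphanylidene)propanethioate | CC(C(=O)SC(C)(C)C)=P(c1ccccc1)(c1ccccc1)c1ccccc1 | intermediate
18 | S-tert-butyl (2E)-3-{2,6-dimethyl-4-oxo-6-[(2R)-4-oxooxetan-2-yl]cyclohex-2-en-1-yl}-2-methylprop-2-enethioate; side chain cis to the oxetanone | CC(C)(C)SC(=O)/C(C)=C/[C@@H]1C(C)=CC(=O)C[C@]1(C)[C@H]1CC(=O)O1 | intermediate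
19 | lithium cross-conjugated dienolate of 18 (deprotonated at the ring CH2) | CC(C)(C)SC(=O)/C(C)=C/[C@@H]1C(C)=CC([O-])=C[C@]1(C)[C@H]1CC(=O)O1.[Li+] | intermediate
20 | lithium thioester enolate of the bicyclo[3.1.1]heptenone (four-membered ring closed, enolate arm anti to the enone bridge) | CC(C)(C)SC([O-])=C(C)[C@@H]1[C@H]2C(=O)C=C(C)[C@@H]1[C@@]2(C)[C@H]1CC(=O)O1.[Li+] | intermediate
21 | S-tert-butyl 9-hydroxy-1,7-dioxolongipin-2-ene-15-thioate; C-15 syn to O-9 | CC(C)(C)SC(=O)[C@]1(C)[C@@H]2[C@H]3C(=O)C=C(C)[C@@H]2[C@@]3(C)[C@H](O)CC1=O | intermediate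
22 | S-tert-butyl 7,9-dihydroxy-1-oxolongipin-2-ene-15-thioate; O-7 anti to O-9 | CC(C)(C)SC(=O)[C@]1(C)[C@@H]2[C@H]3C(=O)C=C(C)[C@@H]2[C@@]3(C)[C@H](O)C[C@H]1O | intermediate
23 | longipin-2-ene-1,7,9,15-tetrol, both C-1 epimers | OC[C@]1(C)[C@@H]2[C@H]3C(O)C=C(C)[C@@H]2[C@@]3(C)[C@H](O)C[C@H]1O | intermediate
24 | 7,9,15-trihydroxylongipin-2-en-1-one | OC[C@]1(C)[C@@H]2[C@H]3C(=O)C=C(C)[C@@H]2[C@@]3(C)[C@H](O)C[C@H]1O | intermediate
25 | angelic acid, (2Z)-2-methylbut-2-enoic acid | C/C=C(/C)C(=O)O | starting material
26 | 15-(angeloyloxy)-7,9-dihydroxylongipin-2-en-1-one | C/C=C(/C)C(=O)OC[C@]1(C)[C@@H]2[C@H]3C(=O)C=C(C)[C@@H]2[C@@]3(C)[C@H](O)C[C@H]1O | intermediate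
27 | angelic anhydride, (2Z)-2-methylbut-2-enoic anhydride | C/C=C(/C)C(=O)OC(=O)/C(C)=C\C | starting material
28 | 7,9,15-tris(angeloyloxy)longipin-2-en-1-one, configuration as in the SMILES | C/C=C(/C)C(=O)OC[C@]1(C)[C@@H]2[C@H]3C(=O)C=C(C)[C@@H]2[C@@]3(C)[C@H](OC(=O)/C(C)=C\C)C[C@H]1OC(=O)/C(C)=C\C | target

**Step count and risks**

Total steps: 16. Longest linear sequence: 14 (steps 1 to 7 and 10 to 16); steps 8 and 9 form a two-step branch.

Step 11 (Proposed new method). What may go wrong: the four-membered ring closure may not compete with reversion of the conjugate adduct, proton transfer to the extended dienolate (loss of the C-4 configuration), intermolecular acylation of the enolate by the lactone of a second molecule, or poor facial control at C-6. The fallback uses known reactions, sets out from 18 and comes back at 21; it closes the four-membered ring by a radical and removes the ketone that would allow the ring to reopen. 18 is brominated at C-11 with PhNMe3Br3 to the α′-bromo enone F1. Luche reduction (NaBH4, CeCl3, MeOH, −78 °C) should give the bromo allylic alcohol F2, and silylation (tert-butyldimethylsilyl triflate, 2,6-lutidine) the silyl ether F3. Bu3SnH and azobisisobutyronitrile at high dilution generate the C-11 alkyl radical, which should close 4-exo-trig onto the enethioate to the cyclobutane thioester F4; this is a known, if demanding, ring closure onto acrylate-type acceptors and is helped here by the quaternary C-10. LiHMDS converts F4 into its thioester enolate, which cannot revert because C-1 is no longer a ketone, and Claisen-type acyl transfer from the β-lactone should give the keto alcohol F5. Bu4NF removes the silyl group to give the allylic alcohol F6, and MnO2 returns the enone 21.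

Step 2. What may go wrong: the cycloaddition onto the trisubstituted, β,β-disubstituted butenolide may be too slow, so that the diene decomposes first or facial selectivity erodes at the temperature needed. The fallback builds the ring stepwise, sets out from 3 and comes back at 8, so steps 3 and 4 are skipped. Hosomi–Sakurai conjugate allylation (allyltrimethylsilane, TiCl4, −78 °C, anti to the menthyloxy group) should give the allyl lactone F7. C-acetylation of the lactone enolate (LDA, then 1-acetylimidazole) gives the α-acetyl lactone F8, and Wacker oxidation (PdCl2, CuCl, O2, DMF/H2O) the diketone F9. Robinson-type aldol condensation (pyrrolidine, AcOH, toluene, reflux) of the methyl ketone onto the acetyl carbonyl then closes the methyl-substituted enone 8 with the cis ring fusion.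

Step 6. What may go wrong: low conversion of the hindered α-quaternary aldehyde, a mismatch between substrate and catalyst facial preference at C-9, or epimerisation at C-4 by the amine base. The fallback separates C–C bond formation from lactonisation, sets out from 9 and comes back at 10. Mukaiyama aldol addition of 1-tert-butoxy-1-(trimethylsilyloxy)ethene under a BINOL–Ti(OiPr)4 Lewis acid (catalyst control) should give the β-hydroxy tert-butyl ester F10. CF3CO2H frees the β-hydroxy acid F11, and PhSO2Cl in pyridine at 0 °C closes the β-lactone 10 with retention at C-9.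

**Further compounds**

F1 | step 11 | α′-bromo enone: 18 brominated at the ring CH2 (C-11), bromide epimers | CC(C)(C)SC(=O)/C(C)=C/[C@@H]1C(C)=CC(=O)C(Br)[C@]1(C)[C@H]1CC(=O)O1
F2 | step 11 | bromo allylic alcohol from F1 (C-1 and C-11 epimers) | CC(C)(C)SC(=O)/C(C)=C/[C@@H]1C(C)=CC(O)C(Br)[C@]1(C)[C@H]1CC(=O)O1
F3 | step 11 | tert-butyldimethylsilyl ether of F2 | CC(C)(C)SC(=O)/C(C)=C/[C@@H]1C(C)=CC(O[Si](C)(C)C(C)(C)C)C(Br)[C@]1(C)[C@H]1CC(=O)O1
F4 | step 11 | bicyclo[3.1.1]heptene thioester with C-1 silyl ether and intact β-lactone (C-1 and C-6 epimers) | CC(C)(C)SC(=O)C(C)[C@@H]1[C@H]2C(O[Si](C)(C)C(C)(C)C)C=C(C)[C@@H]1[C@@]2(C)[C@H]1CC(=O)O1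
F5 | step 11 | S-tert-butyl 1-(tert-butyldimethylsilyloxy)-9-hydroxy-7-oxolongipin-2-ene-15-thioate (C-1 epimers) | CC(C)(C)SC(=O)[C@]1(C)[C@@H]2[C@H]3C(O[Si](C)(C)C(C)(C)C)C=C(C)[C@@H]2[C@@]3(C)[C@H](O)CC1=O
F6 | step 11 | S-tert-butyl 1,9-dihydroxy-7-oxolongipin-2-ene-15-thioate (C-1 epimers) | CC(C)(C)SC(=O)[C@]1(C)[C@@H]2[C@H]3C(O)C=C(C)[C@@H]2[C@@]3(C)[C@H](O)CC1=O
F7 | step 2 | 4-allyl-4-methyl-5-[(1S,2R,5S)-menthyloxy]oxolan-2-one; allyl trans to menthyloxy | C=CC[C@@]1(C)CC(=O)O[C@@H]1O[C@H]1C[C@@H](C)CC[C@@H]1C(C)C
F8 | step 2 | 3-acetyl-4-allyl-4-methyl-5-menthyloxyoxolan-2-one (C-3 epimers, enolisable) | C=CC[C@@]1(C)C(C(C)=O)C(=O)O[C@@H]1O[C@H]1C[C@@H](C)CC[C@@H]1C(C)C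
F9 | step 2 | 3-acetyl-4-methyl-5-menthyloxy-4-(2-oxopropyl)oxolan-2-one (C-3 epimers, enolisable) | CC(=O)C[C@@]1(C)C(C(C)=O)C(=O)O[C@@H]1O[C@H]1C[C@@H](C)CC[C@@H]1C(C)C
F10 | step 6 | tert-butyl (3R)-3-[6-(ethylsulfanylcarbonyl)-1,5-dimethyl-3-oxocyclohex-4-en-1-yl]-3-hydroxypropanoate | CCSC(=O)[C@@H]1C(C)=CC(=O)C[C@]1(C)[C@H](O)CC(=O)OC(C)(C)C
F11 | step 6 | (3R)-3-[6-(ethylsulfanylcarbonyl)-1,5-dimethyl-3-oxocyclohex-4-en-1-yl]-3-hydroxypropanoic acid | CCSC(=O)[C@@H]1C(C)=CC(=O)C[C@]1(C)[C@H](O)CC(=O)O
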